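The data are simulated with made-up constants.

- Follow the Ptn through each flask, and reckon in logarithms.

| setting | south-west | north-east | north | south | south-east |
|---|---|---|---|---|---|
| Sbt | 50.0 mM | 25.0 mM | 50.0 mM | 50.0 mM | 20.0 mM |
| Ptn | 60.0 mM | 35.0 mM | 60.0 mM | 60.0 mM | 24.0 mM |
| Ctl | 0.250 mM | 0.250 mM | 0.380 mM | 0.250 mM | 0.250 mM |
| Pdt |  |  |  | 25.0 mM |  |
| time |  |  |  |  | 52 min |

- south-west run (time / min: [Pdt] / mM): 4.0: 6.5; 12: 14.8; 23: 20.0; 36: 22.8; 52: 25.1
- north-east run (time / min: [Pdt] / mM): 4.0: 5.4; 12: 12.7; 23: 18.5; 36: 20.3; 52: 20.6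
- north run (time / min: [Pdt] / mM): 4.0: 14.2; 12: 30.1; 23: 35.2; 36: 36.0; 52: 36.5
- south run (time / min: [Pdt] / mM): 4.0: 31.6; 12: 40.2; 23: 45.5; 36: 49.2; 52: 49.6

(scatter of a reading: 0.4 mM)

- how the opening rate goes with [Ctl] round the charge of the south-west run: the exponent of the rate at two percent of Sbt gone to Pdt
- Pdt in the south-east run at 52 min, as a share of the Sbt charged

- Overall: Sbt + Ptn -> Pdt, with Ctl as catalyst.
- Constant volume, constant temperature.
- A reading of a species includes what of it is bound.
- An order is taken over about fifteen percent of the charge, up and down.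

- The north-east run stands flat, from 20.3 mM at 36 min to 20.6 mM at 52 min, which is 82.4% of its Sbt charge, with 4.40 mM of Sbt unturned.
- The south-west run has the same Ctl but more Sbt and more Ptn, and it reaches 25.1 mM, more than the north-east run, and is still rising. You may suspect a second route that uses up Ptn.
- For the order in Ctl, compare the first readings of the north and south-west runs: the logarithm of their ratio over that of the Ctl charges gives 1.87.
- One extreme for the south-east run has no Ptn lost. Sbt is then the limiting reagent, and the run can reach 100% of its charge.
- The other extreme gives Ptn the share of its charge that reached Pdt in the north-east run, 58.9%, which makes 70.6% of the Sbt charge.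
- The south-east run should lie between them, since the share of Ptn reaching Pdt is smaller in the south-west run, at 41.8% by its last reading, with its larger Ptn charge.
- Suppose Pdt forms first order in Ptn and the loss is second order. A share of ln(1+u)/u of the Ptn charge then reaches Pdt, where u is the charge over 20.9 mM, the break level: the Ptn level at which both routes run equally fast, a selectivity measure, read here from the flat north-east run.
- The south-east run has the Ctl charge of the north-east run, so take the same break level and suppose the run flat by 52 min: this gives 79.9% of the Sbt charge, your own figure.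
- The forecast gives an order of 1.9 (1.6 to 2.3) and 85% (72% to 95%) of the Sbt charge, more than your own figure, on the view that “The catalyst is dying”.
- The simulation gives an order of 2.1, and 82.7% for the south-east run at 52 min.

    Ctl + Sbt ⇌ Ctl.Sbt, settled at all times (347.0 M⁻¹)
    Ctl + Ptn ⇌ Ctl.Ptn, settled at all times (26.90 M⁻¹)
    Ctl.Sbt + Ctl.Ptn → Pdt + 2 Ctl (2.226 × 10⁵ M⁻¹ min⁻¹)
    2 Sbt ⇌ Sbt2, settled at all times (114.0 M⁻¹)
    2 Ptn → L (1.344 M⁻¹ min⁻¹)

- The south-east run falls short through the conversion of Ptn into L: without that step it gives >99.9% instead of 82.7%. Its Pdt takes 68.9% of the Ptn charge, against 66.6% from the break level. In the north run, the break level multiplied by the rate ratio 2.4 becomes 49.5 mM, which puts 39.3 mM in Pdt, or 65.5% of its Ptn charge. That run reads 36.5 mM at 52 min, which is 60.8% of that charge.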